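The route rests on cutting the CH2–CH2 bond of the ethano bridge between ring A (the para-phenylene ring, bridge carbon on C4) and ring B (the 1,2,3-trisubstituted phenol ring, bridge carbon ortho to its diaryl ether oxygen). Both bridge carbons are benzylic, so the saturated bridge is a latent stilbene. Ring-closing olefin metathesis of an acyclic bis-styrene forms this bond as C=C and closes the 18-membered macrocycle in one operation. A single hydrogenation then saturates it and removes every protecting group. The precursor is the fully assembled (S)-1,2-diarylethanol carrying one vinyl group on ring A and one on ring B, built by palladium-catalysed ketone α-arylation and asymmetric transfer hydrogenation.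

Key step: step 8

Remark: ring C is the catechol ring bearing the carbinol carbon and ring D the 1,3-disubstituted ring; 12 is drawn as the E-alkene, and any Z isomer is carried forward because both converge on 13 in step 9; compounds 1, 3, 5 and 7 are taken as commercial.

Step 1
Reactants: 1 3′,4′,5′-trihydroxyacetophenone
Product: 2 1-(7-hydroxy-2,2-diphenyl-1,3-benzodioxol-5-yl)ethan-1-one
Conditions: Ph2CCl2, Ph2O, 175 °C
Reagents that add atoms: dichlorodiphenylmethane, ClC(Cl)(c1ccccc1)c1ccccc1
Why: Catechol ketalisation with dichlorodiphenylmethane bridges two adjacent phenols as the five-membered diphenylmethylene ketal, and by the symmetry of 1 only one product is possible, leaving the flanking hydroxyl free for the aryl ether formation.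

Step 2
Reactants: 2 1-(7-hydroxy-2,2-diphenyl-1,3-benzodioxol-5-yl)ethan-1-one; 3 4-vinylphenylboronic acid
Product: 4 1-[7-(4-ethenylphenoxy)-2,2-diphenyl-1,3-benzodioxol-5-yl]ethan-1-one
Conditions: Cu(OAc)2 (20 mol %), pyridine, 4 Å MS, O2 (1 atm), CH2Cl2, rt
Reagents that add atoms: none
Why: Chan–Lam–Evans oxidative copper-catalysed O-arylation couples the single free phenol with the arylboronic acid at room temperature, where the methyl ketone, the ketal and the styrene are inert.

Step 3
Reactants: 5 2-fluoro-3-hydroxybenzaldehyde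
Product: 6 3-(benzyloxy)-2-fluorobenzaldehyde
Conditions: BnBr, K2CO3, DMF, rt
Reagents that add atoms: benzyl bromide, BrCc1ccccc1
Why: Williamson etherification masks the only phenol as a hydrogenolysable benzyl ether, so that it cannot deactivate the ring as a phenoxide in the following SNAr step.

Step 4
Reactants: 6 3-(benzyloxy)-2-fluorobenzaldehyde; 7 3-bromophenol
Product: 8 3-(benzyloxy)-2-(3-bromophenoxy)benzaldehyde
Conditions: K2CO3, DMF, 120 °C
Reagents that add atoms: none
Why: Nucleophilic aromatic substitution (SNAr) through a Meisenheimer intermediate, in which the ortho-formyl group activates the C–F bond toward the phenoxide of 7 while the unactivated C–Br bond does not react.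

Step 5
Reactants: 8 3-(benzyloxy)-2-(3-bromophenoxy)benzaldehyde
Product: 9 1-(benzyloxy)-2-(3-bromophenoxy)-3-ethenylbenzene
Conditions: Ph3PCH3Br, KOtBu, THF, 0 °C to rt
Reagents that add atoms: methyltriphenylphosphonium bromide, C[P+](c1ccccc1)(c1ccccc1)c1ccccc1.[Br-]
Why: Wittig methylenation of the non-enolisable aryl aldehyde with the unstabilised ylide gives the terminal styrene, the aryl bromide and the ethers being inert.

Step 6
Reactants: 4 1-[7-(4-ethenylphenoxy)-2,2-diphenyl-1,3-benzodioxol-5-yl]ethan-1-one; 9 1-(benzyloxy)-2-(3-bromophenoxy)-3-ethenylbenzene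
Product: 10 2-{3-[2-(benzyloxy)-6-ethenylphenoxy]phenyl}-1-[7-(4-ethenylphenoxy)-2,2-diphenyl-1,3-benzodioxol-5-yl]ethan-1-one
Conditions: Pd2(dba)3 (2 mol %), Xantphos (5 mol %), NaOtBu (1.3 equiv), toluene, 70 °C
Reagents that add atoms: none
Why: Buchwald–Hartwig-type palladium-catalysed α-arylation of a methyl ketone, in which the sodium enolate of 4 intercepts the arylpalladium bromide formed from 9 and C–C reductive elimination from the chelating Xantphos complex should outrun Heck insertion of the styrenes, the more acidic product enolate stopping the reaction at monoarylation.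

Step 7
Reactants: 10 the diaryl ethanone from step 6
Product: 11 (1S)-2-{3-[2-(benzyloxy)-6-ethenylphenoxy]phenyl}-1-[7-(4-ethenylphenoxy)-2,2-diphenyl-1,3-benzodioxol-5-yl]ethan-1-ol
Conditions: RuCl(p-cymene)[(S,S)-TsDPEN] (2 mol %), HCO2H/Et3N (5:2), CH2Cl2, 30 °C
Reagents that add atoms: none
Why: Noyori asymmetric transfer hydrogenation, in which the (S,S)-TsDPEN ruthenium hydride delivers hydride to the Re face of the aryl ketone through the six-membered Ru–H/N–H transition state with ring C held by a CH–π contact to the p-cymene ligand, setting the (S)-carbinol by catalyst control without reducing the styrenes.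

Step 8
Reactants: 11 the (1S)-bis-styrene alcohol from step 7
Product: 12 (S,E)-macrocyclic stilbene: the 18-membered ring in which ring A C4 and the ring B carbon ortho to the diaryl ether oxygen are joined by an (E)-CH=CH unit, with the (S)-carbinol, the ring B benzyl ether and the ring C diphenylmethylene ketal retained
Conditions: second-generation Grubbs catalyst RuCl2(=CHPh)(H2IMes)(PCy3) (10 mol %, in portions), toluene (1 mM), 80 °C, Ar sparge
Reagents that add atoms: none
Why: The ruthenium benzylidene formed at the unhindered ring A vinyl group undergoes intramolecular [2+2] cycloaddition with the ring B vinyl group, and cycloreversion of the ruthenacyclobutane releases the stilbene and ethylene (Chauvin mechanism). The reaction type is macrocyclic ring-closing olefin metathesis of an α,ω-diene, here two styrenes giving a stilbene. It closes the 18-membered ring by head-to-head union of the two ArCH= carbons, a large-ring closure favoured over oligomerisation by high dilution and driven by loss of ethylene. No stereocentre is created: the (S)-carbinol is remote from the reacting termini and untouched, and the alkene geometry is irrelevant because the alkene is hydrogenated in step 9. The selectivity needed is intramolecular over intermolecular metathesis at the two vinyl groups only, secured by the 1 mM concentration and by the absence of any other alkene; the free alcohol, the ketal and the ethers are inert to the catalyst.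

Step 9
Reactants: 12 the (S,E)-macrocyclic stilbene from step 8
Product: 13 CNP0333307.1, the (S)-configured macrocyclic bis(bibenzyl) tetraol
Conditions: H2 (1 atm), 10% Pd/C, EtOAc/THF, rt
Reagents that add atoms: none
Why: Heterogeneous catalytic hydrogenation saturates the stilbene and hydrogenolyses the benzyl ether and the diphenylmethylene ketal in one operation, while under neutral conditions at room temperature the secondary benzylic alcohol should keep its C–O bond and its configuration.

Compound list
1 | 3′,4′,5′-trihydroxyacetophenone | CC(=O)c1cc(O)c(O)c(O)c1 | starting material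
2 | 1-(7-hydroxy-2,2-diphenyl-1,3-benzodioxol-5-yl)ethan-1-one | CC(=O)c1cc(O)c2OC(c3ccccc3)(c3ccccc3)Oc2c1 | intermediate
3 | 4-vinylphenylboronic acid | OB(O)c1ccc(C=C)cc1 | starting material
4 | 1-[7-(4-ethenylphenoxy)-2,2-diphenyl-1,3-benzodioxol-5-yl]ethan-1-one | CC(=O)c1cc(Oc2ccc(C=C)cc2)c2OC(c3ccccc3)(c3ccccc3)Oc2c1 | intermediate
5 | 2-fluoro-3-hydroxybenzaldehyde | O=Cc1cccc(O)c1F | starting material
6 | 3-(benzyloxy)-2-fluorobenzaldehyde | O=Cc1cccc(OCc2ccccc2)c1F | intermediate
7 | 3-bromophenol | Oc1cccc(Br)c1 | starting material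
8 | 3-(benzyloxy)-2-(3-bromophenoxy)benzaldehyde | O=Cc1cccc(OCc2ccccc2)c1Oc1cccc(Br)c1 | intermediate
9 | 1-(benzyloxy)-2-(3-bromophenoxy)-3-ethenylbenzene | C=Cc1cccc(OCc2ccccc2)c1Oc1cccc(Br)c1 | intermediate
10 | 2-{3-[2-(benzyloxy)-6-ethenylphenoxy]phenyl}-1-[7-(4-ethenylphenoxy)-2,2-diphenyl-1,3-benzodioxol-5-yl]ethan-1-one | C=Cc1ccc(cc1)Oc1cc(cc2OC(c3ccccc3)(c3ccccc3)Oc12)C(=O)Cc1cccc(c1)Oc1c(C=C)cccc1OCc1ccccc1 | intermediate
11 | (1S)-2-{3-[2-(benzyloxy)-6-ethenylphenoxy]phenyl}-1-[7-(4-ethenylphenoxy)-2,2-diphenyl-1,3-benzodioxol-5-yl]ethan-1-ol | C=Cc1ccc(cc1)Oc1cc(cc2OC(c3ccccc3)(c3ccccc3)Oc12)[C@@H](O)Cc1cccc(c1)Oc1c(C=C)cccc1OCc1ccccc1 | intermediate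
12 | (S,E)-macrocyclic stilbene (18-membered ring; ring B O-benzyl, ring C diphenylmethylene ketal, free (S)-carbinol) | O[C@H]1Cc2cccc(c2)Oc2c(OCc3ccccc3)cccc2/C=C/c2ccc(cc2)Oc2cc1cc3OC(c4ccccc4)(c4ccccc4)Oc23 | intermediate
13 | CNP0333307.1, (S)-macrocyclic bis(bibenzyl) tetraol | Oc1cc2cc(c1O)Oc1ccc(cc1)CCc1cccc(O)c1Oc1cccc(c1)C[C@@H]2O | target

Total step count: 9. Longest linear sequence: 7 steps (steps 3 to 9, from 5).

Steps most likely to fail

Step 8 (ring-closing metathesis). Intermolecular metathesis may outrun ring closure, because the ring B vinyl group is flanked by the aryloxy substituent; this would give open-chain and cyclic dimeric stilbenes. The catalyst may also decay over the long reaction time that dilution demands. The fallback closes the same bond by an irreversible reductive carbonyl coupling; it sets out from 11 and comes back at 12. The carbinol of 11 is silylated (TBSCl, imidazole, DMF) to the tert-butyldimethylsilyl ether F1. Both vinyl groups are cleaved by Lemieux–Johnson oxidation (OsO4 cat., NaIO4, 2,6-lutidine, dioxane/H2O) to the dialdehyde F2. Intramolecular McMurry coupling with low-valent titanium (TiCl4, Zn, pyridine, THF, reflux, slow addition) gives the silylated macrocyclic stilbene F3. TBAF in THF then returns 12.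

Step 6 (α-arylation). Heck-type insertion of a styrene into the arylpalladium intermediate, or a second arylation of the product enolate, may consume the coupling partners. The fallback forms the same ketone without palladium, by acylation of a benzylic Grignard reagent; it sets out from 9 and 3 and comes back at 10. Commercial methyl gallate (COC(=O)c1cc(O)c(O)c(O)c1) is ketalised with dichlorodiphenylmethane as in step 1 to the phenol ester F4. Chan–Lam coupling with 3 as in step 2 gives the aryl ether ester F5. MeNH(OMe)·HCl and i-PrMgCl in THF at −20 °C give the Weinreb amide F6. In parallel, 9 is converted with Mg in THF into the arylmagnesium bromide F7 (not isolated), which is trapped with paraformaldehyde to the benzylic alcohol F8. SOCl2 in CH2Cl2 gives the benzylic chloride F9. Mg in THF gives the benzylmagnesium chloride F10 (not isolated), which adds to F6 at 0 °C. The chelated tetrahedral intermediate collapses on work-up to 10.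

Step 9 (global hydrogenation). Once the para-phenol of ring C is unveiled, hydrogenolysis of the benzylic C–O bond of the carbinol may set in and destroy the stereocentre; cleavage of the diphenylmethylene ketal may also stall. The fallback shields the carbinol during the reduction; it sets out from 12 and comes back at 13. Silylation (TESCl, imidazole, DMF) gives the triethylsilyl ether F11. Hydrogenation (H2, 10% Pd/C, EtOAc, rt) gives the silylated tetraphenol macrocycle F12, in which the bulky silyl ether should resist C–O hydrogenolysis. Buffered HF·pyridine in pyridine/THF at 0 °C then releases 13.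

Further compounds
F1 | step 8 | tert-butyldimethylsilyl ether of 11 | C=Cc1ccc(cc1)Oc1cc(cc2OC(c3ccccc3)(c3ccccc3)Oc12)[C@@H](O[Si](C)(C)C(C)(C)C)Cc1cccc(c1)Oc1c(C=C)cccc1OCc1ccccc1
F2 | step 8 | dialdehyde from cleavage of both vinyl groups of F1 | O=Cc1ccc(cc1)Oc1cc(cc2OC(c3ccccc3)(c3ccccc3)Oc12)[C@@H](O[Si](C)(C)C(C)(C)C)Cc1cccc(c1)Oc1c(C=O)cccc1OCc1ccccc1
F3 | step 8 | tert-butyldimethylsilyl ether of 12 | CC(C)(C)[Si](C)(C)O[C@H]1Cc2cccc(c2)Oc2c(OCc3ccccc3)cccc2/C=C/c2ccc(cc2)Oc2cc1cc3OC(c4ccccc4)(c4ccccc4)Oc23
F4 | step 6 | methyl 7-hydroxy-2,2-diphenyl-1,3-benzodioxole-5-carboxylate | COC(=O)c1cc(O)c2OC(c3ccccc3)(c3ccccc3)Oc2c1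
F5 | step 6 | methyl 7-(4-ethenylphenoxy)-2,2-diphenyl-1,3-benzodioxole-5-carboxylate | COC(=O)c1cc(Oc2ccc(C=C)cc2)c2OC(c3ccccc3)(c3ccccc3)Oc2c1
F6 | step 6 | 7-(4-ethenylphenoxy)-N-methoxy-N-methyl-2,2-diphenyl-1,3-benzodioxole-5-carboxamide | CON(C)C(=O)c1cc(Oc2ccc(C=C)cc2)c2OC(c3ccccc3)(c3ccccc3)Oc2c1
F7 | step 6 | {3-[2-(benzyloxy)-6-ethenylphenoxy]phenyl}magnesium bromide | C=Cc1cccc(OCc2ccccc2)c1Oc1cccc([Mg]Br)c1
F8 | step 6 | {3-[2-(benzyloxy)-6-ethenylphenoxy]phenyl}methanol | C=Cc1cccc(OCc2ccccc2)c1Oc1cccc(CO)c1
F9 | step 6 | 1-(benzyloxy)-2-[3-(chloromethyl)phenoxy]-3-ethenylbenzene | C=Cc1cccc(OCc2ccccc2)c1Oc1cccc(CCl)c1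
F10 | step 6 | {3-[2-(benzyloxy)-6-ethenylphenoxy]benzyl}magnesium chloride | C=Cc1cccc(OCc2ccccc2)c1Oc1cccc(C[Mg]Cl)c1
F11 | step 9 | triethylsilyl ether of 12 | CC[Si](CC)(CC)O[C@H]1Cc2cccc(c2)Oc2c(OCc3ccccc3)cccc2/C=C/c2ccc(cc2)Oc2cc1cc3OC(c4ccccc4)(c4ccccc4)Oc23
F12 | step 9 | triethylsilyl ether of 13 at the carbinol oxygen | Oc1cc2cc(c1O)Oc1ccc(cc1)CCc1cccc(O)c1Oc1cccc(c1)C[C@@H]2O[Si](CC)(CC)CC
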